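**Retrosynthetic overview**

1. The target acid comes from its tert-butyl ester by silyl triflate ester cleavage in the last step.
2. Benzene ring A of that ester is cut into a pyranonyl α-diazo ketone and tert-butyl (R)-3-(methoxyethynyl)octanoate. The forward cascade is a photochemical Wolff shift (C8–C8a), a [2+2] addition (C5–C6, C7–C8), a 4π opening and a 6π closure (C4a–C5). The strategy rests on the hexasubstituted ring A (C4a, C5, C6, C7, C8, C8a) with three unlike oxygens: free OH on C5 from the ketene carbonyl, OMe on C7 from the alkyne, ring O1 on C8a from the pyranone enol ether.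
3. The diazo ketone comes from cis-2,3-dimethyl-dihydropyranone-6-carboxylic acid (Negishi acylation, detrifluoroacetylative diazo transfer). The acid comes from an Evans syn-aldol methyl ketone and di-tert-butyl oxalate (Claisen condensation, cyclodehydration).
4. The methoxyalkyne comes from tert-butyl (R)-3-formyloctanoate (methoxymethylenation, bromination, double dehydrobromination), itself from Evans alkylation of a heptanoyl imide with tert-butyl bromoacetate.
5. Ring order: the oxygen heterocycle (O1, C2, C3, C4, C4a, C8a) first, benzene ring A second.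

Key step: step 17

Assumption: chroman-4-one numbering (O1, C2, C3, C4, C4a, C5–C8, C8a) is used for the target, and the dihydropyranone is numbered O1, C2(Me), C3(Me), C4(=O), C5, C6 throughout; the benzylic center is (R) and the C2/C3 methyl groups are cis (2S,3R).

**Route**

Step 1
Reactants: 1 (R)-4-benzyl-3-propanoyloxazolidin-2-one; 2 acetaldehyde
Product: 3 (R)-4-benzyl-3-[(2R,3S)-3-hydroxy-2-methylbutanoyl]oxazolidin-2-one
Conditions: Bu2BOTf, iPr2NEt, CH2Cl2, −78 → 0 °C; 2, −78 → 0 °C; pH 7 buffer, MeOH, H2O2, 0 °C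
Reagents that add atoms: none
Why: Evans boron aldol reaction: the Z-dibutylboron enolate should add to acetaldehyde through a Zimmerman–Traxler chair on the face remote from the auxiliary benzyl group, setting the syn pair C2 (R) and C3 (S) of the acyl chain, which become C3 and C2 of the pyranone.

Step 2
Reactants: 3 (R)-4-benzyl-3-[(2R,3S)-3-hydroxy-2-methylbutanoyl]oxazolidin-2-one
Product: 4 (2R,3S)-3-hydroxy-N-methoxy-N,2-dimethylbutanamide
Conditions: MeNHOMe·HCl, AlMe3, CH2Cl2, −20 → 0 °C; aq. HCl (0.5 M)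
Reagents that add atoms: N,O-dimethylhydroxylamine hydrochloride, CNOC.Cl
Why: Weinreb transamidation with the aluminium amide: the free C3 hydroxyl binds aluminium and delivers the amide to the exocyclic carbonyl, so the auxiliary should be displaced without touching the C2 center.

Step 3
Reactants: 4 (2R,3S)-3-hydroxy-N-methoxy-N,2-dimethylbutanamide
Product: 5 (2R,3S)-N-methoxy-N,2-dimethyl-3-[(triethylsilyl)oxy]butanamide
Conditions: Et3SiCl, imidazole, DMF, 0 → 20 °C
Reagents that add atoms: chlorotriethylsilane, CC[Si](Cl)(CC)CC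
Why: Standard silylation of a secondary alcohol, needed so that the later enolate chemistry meets no free hydroxyl; the triethylsilyl group is chosen because acid removes it in step 6.

Step 4
Reactants: 5 (2R,3S)-N-methoxy-N,2-dimethyl-3-[(triethylsilyl)oxy]butanamide
Product: 6 (3R,4S)-3-methyl-4-[(triethylsilyl)oxy]pentan-2-one
Conditions: MeMgBr, THF, 0 °C; aq. NH4Cl
Reagents that add atoms: methylmagnesium bromide, C[Mg]Br
Why: Weinreb ketone synthesis: the magnesium chelate of the tetrahedral adduct should stop at the ketone stage and the C3 center is not enolized by the Grignard reagent at 0 °C.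

Step 5
Reactants: 6 (3R,4S)-3-methyl-4-[(triethylsilyl)oxy]pentan-2-one; 7 di-tert-butyl oxalate
Product: 8 tert-butyl (5R,6S)-5-methyl-2,4-dioxo-6-[(triethylsilyl)oxy]heptanoate (present largely as its enol)
Conditions: LiN(SiMe3)2 (1.1 equiv), THF, −78 °C; 7 (1.3 equiv), −78 → 0 °C; aq. NH4Cl/HCl to pH 4
Reagents that add atoms: none
Why: Crossed Claisen condensation: the amide base should deprotonate the unhindered methyl group kinetically, the non-enolizable oxalate acylates this enolate, and the released tert-butoxide stores the product as its diketonate, which keeps the C5 center from enolizing.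

Step 6
Reactants: 8 tert-butyl (5R,6S)-5-methyl-2,4-dioxo-6-[(triethylsilyl)oxy]heptanoate
Product: 11 (2S,3R)-2,3-dimethyl-4-oxo-3,4-dihydro-2H-pyran-6-carboxylic acid, via hydroxy diketo ester 9 (not isolated), via pyranone tert-butyl ester 10 (not isolated)
Conditions: CF3CO2H/CH2Cl2 (1:4), 0 → 20 °C; evaporation from toluene
Reagents that add atoms: none
Why: Acid-mediated cyclodehydration: after loss of the silyl group the C6 hydroxyl should add to the C2 ketone to a six-membered hemiketal that dehydrates to the vinylogous ester (ring closed by O-attack on a carbonyl carbon, 6-exo-trig), the same acid cleaves the tert-butyl ester, and the base-free medium leaves the cis C2/C3 pair alone.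

Step 7
Reactants: 12 5-bromo-2-methylpent-2-ene
Product: 13 (4-methylpent-3-en-1-yl)zinc bromide (THF solution, used directly)
Conditions: Zn dust (activated with BrCH2CH2Br and Me3SiCl), LiCl, THF, 50 °C
Reagents that add atoms: zinc, [Zn]
Why: Direct insertion of zinc into a primary alkyl bromide, promoted by LiCl, should give an alkylzinc halide that tolerates ketones and enones.

Step 8
Reactants: 11 (2S,3R)-2,3-dimethyl-4-oxo-3,4-dihydro-2H-pyran-6-carboxylic acid; 13 (4-methylpent-3-en-1-yl)zinc bromide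
Product: 15 (2S,3R)-2,3-dimethyl-6-(5-methylhex-4-enoyl)-2,3-dihydro-4H-pyran-4-one, via acid chloride 14 (not isolated)
Conditions: (COCl)2, DMF (cat.), CH2Cl2, 0 → 20 °C, evaporation; then 13, Pd(PPh3)4 (5 mol %), THF, 0 → 20 °C
Reagents that add atoms: none
Why: Negishi acylation: zerovalent palladium inserts into the acyl C–Cl bond of 14, the alkylzinc bromide transmetalates and reductive elimination gives the ketone, while the organozinc reagent should add neither to the C4 ketone nor to the enone of the pyranone.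

Step 9
Reactants: 15 (2S,3R)-2,3-dimethyl-6-(5-methylhex-4-enoyl)-2,3-dihydro-4H-pyran-4-one
Product: 17 (2S,3R)-6-(2-diazo-5-methylhex-4-enoyl)-2,3-dimethyl-2,3-dihydro-4H-pyran-4-one, via trifluoroacetyl ketone 16 (not isolated)
Conditions: LiN(SiMe3)2 (1.05 equiv), THF, −78 °C; CF3CO2CH2CF3, −78 °C; aq. HCl work-up; then MsN3, Et3N, H2O (1 equiv), MeCN, 20 °C
Reagents that add atoms: methanesulfonyl azide, CS(=O)(=O)N=[N+]=[N-]
Why: Detrifluoroacetylative diazo transfer (a deacylative Regitz diazo transfer): the amide base should remove a proton from the unhindered side-chain CH2 of the more acidic acyl ketone rather than the tertiary C3–H of the vinylogous ester, trifluoroacetylation makes this carbon acidic enough for diazo transfer with Et3N, and the trifluoroacetyl group leaves on the sulfonamide.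

Step 10
Reactants: 18 (S)-4-benzyloxazolidin-2-one; 19 heptanoyl chloride
Product: 20 (S)-4-benzyl-3-heptanoyloxazolidin-2-one
Conditions: n-BuLi, THF, −78 °C; 19, −78 → 0 °C
Reagents that add atoms: none
Why: N-Acylation of the lithiated oxazolidinone by an acid chloride, a standard way to load an Evans auxiliary.

Step 11
Reactants: 20 (S)-4-benzyl-3-heptanoyloxazolidin-2-one; 21 tert-butyl bromoacetate
Product: 22 tert-butyl (3R)-3-{[(4S)-4-benzyl-2-oxo-1,3-oxazolidin-3-yl]carbonyl}octanoate
Conditions: NaN(SiMe3)2, THF, −78 °C; 21, −78 → −40 °C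
Reagents that add atoms: none
Why: Evans asymmetric alkylation: the chelated Z-sodium enolate should be alkylated by the reactive bromoacetate on the face opposite the benzyl group, which sets the side-chain center as (R).

Step 12
Reactants: 22 tert-butyl (3R)-3-{[(4S)-4-benzyl-2-oxo-1,3-oxazolidin-3-yl]carbonyl}octanoate
Product: 23 tert-butyl (3R)-3-(hydroxymethyl)octanoate
Conditions: LiBH4, MeOH (1 equiv), Et2O, 0 °C; aq. NH4Cl
Reagents that add atoms: none
Why: Reductive cleavage of the N-acyl oxazolidinone: LiBH4 should reduce the activated exocyclic imide carbonyl to the primary alcohol much faster than the hindered tert-butyl ester, whose bulk also slows lactonization of the hydroxy ester.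

Step 13
Reactants: 23 tert-butyl (3R)-3-(hydroxymethyl)octanoate
Product: 24 tert-butyl (3R)-3-formyloctanoate
Conditions: Dess–Martin periodinane, CH2Cl2, 0 → 20 °C
Reagents that add atoms: none
Why: Dess–Martin oxidation should give the α-branched aldehyde under near-neutral conditions without epimerization at C3.

Step 14
Reactants: 24 tert-butyl (3R)-3-formyloctanoate
Product: 25 tert-butyl (3R)-3-(2-methoxyethenyl)octanoate (E/Z mixture)
Conditions: Ph3P(CH2OMe)Cl, KN(SiMe3)2, THF, 0 °C; then 24, −78 → 0 °C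
Reagents that add atoms: (methoxymethyl)triphenylphosphonium chloride, COC[P+](c1ccccc1)(c1ccccc1)c1ccccc1.[Cl-]
Why: Wittig methoxymethylenation: the non-stabilized ylide should add to the aldehyde at −78 °C faster than it enolizes it, and both enol ether isomers are used since the geometry is lost in step 15.

Step 15
Reactants: 25 tert-butyl (3R)-3-(2-methoxyethenyl)octanoate
Product: 27 tert-butyl (3R)-3-(1-bromo-2-methoxyethenyl)octanoate (E/Z mixture), via dibromide 26 (not isolated)
Conditions: Br2, CH2Cl2, −78 °C; then iPr2NEt, −78 → 20 °C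
Reagents that add atoms: bromine, BrBr
Why: Bromine adds to the electron-rich enol ether, the α-bromo ether of 26 ionizes to an oxocarbenium ion and the hindered amine removes the adjacent C–H (dehydrobromination), which should give the β-bromo enol ether without touching the C3 center.

Step 16
Reactants: 27 tert-butyl (3R)-3-(1-bromo-2-methoxyethenyl)octanoate
Product: 28 tert-butyl (3R)-3-(methoxyethynyl)octanoate
Conditions: LiN(iPr)2 (3 equiv), THF, −78 → −20 °C; pH 7 phosphate buffer
Reagents that add atoms: none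
Why: Base-induced dehydrobromination of the β-bromo enol ether to the alkynyl ether (classical alkoxyalkyne synthesis): the first equivalent of amide stores the tert-butyl ester as its lithium enolate, further base removes HBr from the vinyl bromide, and the C3 center, which is β to the ester and only propargylic, should not be deprotonated at low temperature.

Step 17
Reactants: 17 (2S,3R)-6-(2-diazo-5-methylhex-4-enoyl)-2,3-dimethyl-2,3-dihydro-4H-pyran-4-one; 28 tert-butyl (3R)-3-(methoxyethynyl)octanoate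
Product: 33 tert-butyl (3R)-3-[(2S,3R)-5-hydroxy-7-methoxy-2,3-dimethyl-8-(3-methylbut-2-en-1-yl)-4-oxo-3,4-dihydro-2H-chromen-6-yl]octanoate, via vinylketene 29 (not isolated), via vinylcyclobutenone 30 (not isolated), via dienylketene 31 (not isolated), via cyclohexadienone 32 (not isolated)
Conditions: 28 (1.5 equiv), hν (medium-pressure Hg lamp, Pyrex filter, λ > 300 nm), degassed ClCH2CH2Cl (0.2 M), 20 °C; then 80 °C
Reagents that add atoms: none
Why: Light expels N2 from 17 and the pyranonyl group shifts to the diazo carbon (Wolff rearrangement, bond C8–C8a) to give vinylketene 29, whose electrophilic ketene carbon adds to the oxygen-remote carbon of 28 in a polar [2+2] cycloaddition (C5–C6 and C7–C8) to give 30; on warming, 30 opens by a reversible conrotatory 4π-electrocyclic reaction to dienylketene 31, which closes by 6π-electrocyclization (C4a–C5) to dienone 32 and tautomerizes to the phenol. The closest known reaction is the second-generation Danheiser benzannulation, in which α-diazo-α,β-unsaturated ketones are photolysed with alkoxy- or siloxyalkynes; the α-alkyl substituent and the vinylogous-ester enone are the untested points of this substrate. Ring A is closed by the thermal disrotatory 6π-electrocyclization of the ketene carbon onto pyranone C5, the other ring bonds coming from the Wolff shift and the [2+2] step. No stereocenter is created: the quaternary carbon of 30 becomes planar again, and the cis C2/C3 pair and the side-chain center are spectators in a neutral aprotic medium. The step needs one regiochemical sense in the [2+2] addition, which the oxygen-polarized alkyne secures, so that OH can end only on C5, OMe only on C7 and O1 only on C8a. It also needs the Wolff shift to outrun the 1,2-hydrogen shift from the α-CH2 and enone photochemistry at the prenyl alkene, for which direct irradiation above 300 nm and the excess of 28 as ketene trap are chosen, while the chelated and flanked C5–OH of 33 should be a poor acceptor for residual ketene.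

Step 18
Reactants: 33 tert-butyl (3R)-3-[(2S,3R)-5-hydroxy-7-methoxy-2,3-dimethyl-8-(3-methylbut-2-en-1-yl)-4-oxo-3,4-dihydro-2H-chromen-6-yl]octanoate
Product: 35 (3R)-3-[(2S,3R)-5-hydroxy-7-methoxy-2,3-dimethyl-8-(3-methylbut-2-en-1-yl)-4-oxo-3,4-dihydro-2H-chromen-6-yl]octanoic acid (CNP0217102.1), via bis-silyl derivative 34 (not isolated)
Conditions: Me3SiOTf (2.5 equiv), 2,6-lutidine (3.5 equiv), CH2Cl2, 0 °C; then H2O (pH 5 citrate buffer)
Reagents that add atoms: none
Why: Silyl triflate cleavage of the tert-butyl ester: silylation of the ester carbonyl and loss of the tert-butyl cation as isobutene give the silyl ester 34 without protic acid (prenyl alkene safe) and with a base too weak to epimerize C3, the limited reagent charge at 0 °C is meant to keep the C4 ketone from enol silylation, and water then hydrolyzes the silyl ester and the aryl silyl ether.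

**Compound list**

1 | (R)-4-benzyl-3-propanoyloxazolidin-2-one | CCC(=O)N1[C@H](Cc2ccccc2)COC1=O | starting material
2 | acetaldehyde | CC=O | starting material
3 | (R)-4-benzyl-3-[(2R,3S)-3-hydroxy-2-methylbutanoyl]oxazolidin-2-one | C[C@H](O)[C@@H](C)C(=O)N1[C@H](Cc2ccccc2)COC1=O | intermediate
4 | (2R,3S)-3-hydroxy-N-methoxy-N,2-dimethylbutanamide | C[C@H](O)[C@@H](C)C(=O)N(C)OC | intermediate
5 | (2R,3S)-N-methoxy-N,2-dimethyl-3-[(triethylsilyl)oxy]butanamide | C[C@H](O[Si](CC)(CC)CC)[C@@H](C)C(=O)N(C)OC | intermediate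
6 | (3R,4S)-3-methyl-4-[(triethylsilyl)oxy]pentan-2-one | C[C@H](O[Si](CC)(CC)CC)[C@@H](C)C(C)=O | intermediate
7 | di-tert-butyl oxalate | CC(C)(C)OC(=O)C(=O)OC(C)(C)C | starting material
8 | tert-butyl (5R,6S)-5-methyl-2,4-dioxo-6-[(triethylsilyl)oxy]heptanoate | C[C@H](O[Si](CC)(CC)CC)[C@@H](C)C(=O)CC(=O)C(=O)OC(C)(C)C | intermediate
9 | tert-butyl (5R,6S)-6-hydroxy-5-methyl-2,4-dioxoheptanoate | C[C@H](O)[C@@H](C)C(=O)CC(=O)C(=O)OC(C)(C)C | intermediate (not isolated)
10 | tert-butyl (2S,3R)-2,3-dimethyl-4-oxo-3,4-dihydro-2H-pyran-6-carboxylate | CC(C)(C)OC(=O)C1=CC(=O)[C@H](C)[C@H](C)O1 | intermediate (not isolated)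
11 | (2S,3R)-2,3-dimethyl-4-oxo-3,4-dihydro-2H-pyran-6-carboxylic acid | OC(=O)C1=CC(=O)[C@H](C)[C@H](C)O1 | intermediate
12 | 5-bromo-2-methylpent-2-ene | CC(C)=CCCBr | starting material
13 | (4-methylpent-3-en-1-yl)zinc bromide | CC(C)=CCC[Zn]Br | intermediate
14 | (2S,3R)-2,3-dimethyl-4-oxo-3,4-dihydro-2H-pyran-6-carbonyl chloride | ClC(=O)C1=CC(=O)[C@H](C)[C@H](C)O1 | intermediate (not isolated)
15 | (2S,3R)-2,3-dimethyl-6-(5-methylhex-4-enoyl)-2,3-dihydro-4H-pyran-4-one | CC(C)=CCCC(=O)C1=CC(=O)[C@H](C)[C@H](C)O1 | intermediate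
16 | (2S,3R)-2,3-dimethyl-6-[5-methyl-2-(trifluoroacetyl)hex-4-enoyl]-2,3-dihydro-4H-pyran-4-one (epimers at the side-chain carbon, enolized) | CC(C)=CCC(C(=O)C(F)(F)F)C(=O)C1=CC(=O)[C@H](C)[C@H](C)O1 | intermediate (not isolated)
17 | (2S,3R)-6-(2-diazo-5-methylhex-4-enoyl)-2,3-dimethyl-2,3-dihydro-4H-pyran-4-one | CC(C)=CCC(=[N+]=[N-])C(=O)C1=CC(=O)[C@H](C)[C@H](C)O1 | intermediate
18 | (S)-4-benzyloxazolidin-2-one | O=C1N[C@@H](Cc2ccccc2)CO1 | starting material
19 | heptanoyl chloride | CCCCCCC(=O)Cl | starting material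
20 | (S)-4-benzyl-3-heptanoyloxazolidin-2-one | CCCCCCC(=O)N1[C@@H](Cc2ccccc2)COC1=O | intermediate
21 | tert-butyl bromoacetate | CC(C)(C)OC(=O)CBr | starting material
22 | tert-butyl (3R)-3-{[(4S)-4-benzyl-2-oxo-1,3-oxazolidin-3-yl]carbonyl}octanoate | CCCCC[C@H](CC(=O)OC(C)(C)C)C(=O)N1[C@@H](Cc2ccccc2)COC1=O | intermediate
23 | tert-butyl (3R)-3-(hydroxymethyl)octanoate | CCCCC[C@H](CC(=O)OC(C)(C)C)CO | intermediate
24 | tert-butyl (3R)-3-formyloctanoate | CCCCC[C@H](CC(=O)OC(C)(C)C)C=O | intermediate
25 | tert-butyl (3R)-3-(2-methoxyethenyl)octanoate (E/Z mixture) | CCCCC[C@H](CC(=O)OC(C)(C)C)C=COC | intermediate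
26 | tert-butyl (3R)-3-(1,2-dibromo-2-methoxyethyl)octanoate (diastereomer mixture) | CCCCC[C@H](CC(=O)OC(C)(C)C)C(Br)C(Br)OC | intermediate (not isolated)
27 | tert-butyl (3R)-3-(1-bromo-2-methoxyethenyl)octanoate (E/Z mixture) | CCCCC[C@H](CC(=O)OC(C)(C)C)C(Br)=COC | intermediate
28 | tert-butyl (3R)-3-(methoxyethynyl)octanoate | CCCCC[C@H](CC(=O)OC(C)(C)C)C#COC | intermediate
29 | 2-[(2S,3R)-2,3-dimethyl-4-oxo-3,4-dihydro-2H-pyran-6-yl]-5-methylhexa-1,4-dien-1-one (vinylketene) | CC(C)=CCC(=C=O)C1=CC(=O)[C@H](C)[C@H](C)O1 | intermediate (not isolated)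
30 | tert-butyl (3R)-3-{3-[(2S,3R)-2,3-dimethyl-4-oxo-3,4-dihydro-2H-pyran-6-yl]-2-methoxy-3-(3-methylbut-2-en-1-yl)-4-oxocyclobut-1-en-1-yl}octanoate (both epimers at the ring quaternary carbon) | CCCCC[C@H](CC(=O)OC(C)(C)C)C1=C(OC)C(CC=C(C)C)(C1=O)C2=CC(=O)[C@H](C)[C@H](C)O2 | intermediate (not isolated)
31 | tert-butyl (3R)-3-{4-[(2S,3R)-2,3-dimethyl-4-oxo-3,4-dihydro-2H-pyran-6-yl]-3-methoxy-7-methyl-1-oxoocta-1,3,6-trien-2-yl}octanoate (dienylketene, both C3=C4 isomers in equilibrium through 30) | CCCCC[C@H](CC(=O)OC(C)(C)C)C(=C=O)C(OC)=C(CC=C(C)C)C1=CC(=O)[C@H](C)[C@H](C)O1 | intermediate (not isolated)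
32 | tert-butyl (3R)-3-[(2S,3R)-7-methoxy-2,3-dimethyl-8-(3-methylbut-2-en-1-yl)-4,5-dioxo-3,4,4a,5-tetrahydro-2H-chromen-6-yl]octanoate | CCCCC[C@H](CC(=O)OC(C)(C)C)C1=C(OC)C(CC=C(C)C)=C2O[C@@H](C)[C@@H](C)C(=O)C2C1=O | intermediate (not isolated)
33 | tert-butyl (3R)-3-[(2S,3R)-5-hydroxy-7-methoxy-2,3-dimethyl-8-(3-methylbut-2-en-1-yl)-4-oxo-3,4-dihydro-2H-chromen-6-yl]octanoate | CCCCC[C@H](CC(=O)OC(C)(C)C)c1c(O)c2c(c(CC=C(C)C)c1OC)O[C@@H](C)[C@@H](C)C2=O | intermediate
34 | trimethylsilyl (3R)-3-[(2S,3R)-7-methoxy-2,3-dimethyl-8-(3-methylbut-2-en-1-yl)-4-oxo-5-[(trimethylsilyl)oxy]-3,4-dihydro-2H-chromen-6-yl]octanoate | CCCCC[C@H](CC(=O)O[Si](C)(C)C)c1c(O[Si](C)(C)C)c2c(c(CC=C(C)C)c1OC)O[C@@H](C)[C@@H](C)C2=O | intermediate (not isolated)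
35 | (3R)-3-[(2S,3R)-5-hydroxy-7-methoxy-2,3-dimethyl-8-(3-methylbut-2-en-1-yl)-4-oxo-3,4-dihydro-2H-chromen-6-yl]octanoic acid | CCCCC[C@H](CC(=O)O)c1c(O)c2c(c(CC=C(C)C)c1OC)O[C@@H](C)[C@@H](C)C2=O | target

**Step count**

Total: 18 steps. Longest linear sequence: 10 steps (1, 2, 3, 4, 5, 6, 8, 9, 17, 18).

**Steps most likely to fail**

1. Step 17. On loss of N2 a hydrogen of the neighbouring CH2 may migrate to the carbene carbon faster than the pyranonyl group does, or the excited enone may react with the prenyl alkene, so that little ketene reaches the alkyne. The fallback removes the α-alkyl group from the diazo ketone and adds the prenyl group at the end. It sets out from acid 11 through its chloride 14. Negishi coupling with MeZnCl and Pd(PPh3)4 would give (2S,3R)-6-acetyl-2,3-dimethyl-2,3-dihydro-4H-pyran-4-one F1. LiN(SiMe3)2 and CF3CO2CH2CF3 would give 4,4,4-trifluoro-1-[(2S,3R)-2,3-dimethyl-4-oxo-3,4-dihydro-2H-pyran-6-yl]butane-1,3-dione F2, and MsN3 with Et3N would give (2S,3R)-6-(diazoacetyl)-2,3-dimethyl-2,3-dihydro-4H-pyran-4-one F3, which has no α-alkyl hydrogen to shift. Photolysis of F3 with 28 under the conditions of step 17 should give the C8-unsubstituted ester tert-butyl (3R)-3-[(2S,3R)-5-hydroxy-7-methoxy-2,3-dimethyl-4-oxo-3,4-dihydro-2H-chromen-6-yl]octanoate F4. N-Bromosuccinimide in CH2Cl2 at 0 °C should brominate the only free ring position to give tert-butyl (3R)-3-[(2S,3R)-8-bromo-5-hydroxy-7-methoxy-2,3-dimethyl-4-oxo-3,4-dihydro-2H-chromen-6-yl]octanoate F5. Stille coupling of F5 with tributyl(3-methylbut-2-en-1-yl)stannane and Pd(PPh3)4 in DMF at 100 °C comes back to the route at 33.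

2. Step 16. Dehydrobromination may stall for the isomer with H and Br on the same side, the base may isomerize the alkyne to an allene and so erode the propargylic center, and the methyl ynol ether may hydrate on work-up. The fallback replaces the methoxyalkyne by a siloxyalkyne and sets out from imide 22. BrMgOEt (from EtMgBr and EtOH) in THF at 0 °C would give 4-tert-butyl 1-ethyl (2R)-2-pentylbutanedioate F6. Kowalski homologation (LiCHBr2 from CH2Br2 and lithium 2,2,6,6-tetramethylpiperidide at −78 °C, then n-BuLi, the ynolate trapped with iPr3SiOTf; the tert-butyl ester is held as its lithium enolate) would give tert-butyl (3R)-3-({[tri(propan-2-yl)silyl]oxy}ethynyl)octanoate F7. Benzannulation of F7 with 17 as in step 17 should give tert-butyl (3R)-3-[(2S,3R)-5-hydroxy-2,3-dimethyl-8-(3-methylbut-2-en-1-yl)-4-oxo-7-{[tri(propan-2-yl)silyl]oxy}-3,4-dihydro-2H-chromen-6-yl]octanoate F8. Bu4NF buffered with AcOH would give tert-butyl (3R)-3-[(2S,3R)-5,7-dihydroxy-2,3-dimethyl-8-(3-methylbut-2-en-1-yl)-4-oxo-3,4-dihydro-2H-chromen-6-yl]octanoate F9. Me3SiCHN2 in MeOH/toluene should methylate only its non-chelated C7–OH and comes back to the route at 33.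

3. Step 9. The amide base may deprotonate C3–H of the pyranone instead of the side-chain CH2, which would scramble the cis C2/C3 pair, or may degrade the ene-dione. The fallback avoids strong base and sets out from acid 11 through its chloride 14. Stork acylation with 4-[(1E)-5-methylhexa-1,4-dien-1-yl]morpholine F10 (from 5-methylhex-4-enal and morpholine) and Et3N in CH2Cl2 at 0 °C would give (2S,3R)-2,3-dimethyl-6-[5-methyl-2-(morpholin-4-ylmethylidene)hex-4-enoyl]-2,3-dihydro-4H-pyran-4-one F11. Mild hydrolysis (aq. AcOH/NaOAc) would give 2-{[(2S,3R)-2,3-dimethyl-4-oxo-3,4-dihydro-2H-pyran-6-yl]carbonyl}-5-methylhex-4-enal F12. Regitz deformylative diazo transfer (MsN3, Et3N, MeCN, 0 °C) comes back to the route at 17.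

**Further compounds**

F1 | step 17 | (2S,3R)-6-acetyl-2,3-dimethyl-2,3-dihydro-4H-pyran-4-one | CC(=O)C1=CC(=O)[C@H](C)[C@H](C)O1
F2 | step 17 | 4,4,4-trifluoro-1-[(2S,3R)-2,3-dimethyl-4-oxo-3,4-dihydro-2H-pyran-6-yl]butane-1,3-dione | O=C(CC(=O)C(F)(F)F)C1=CC(=O)[C@H](C)[C@H](C)O1
F3 | step 17 | (2S,3R)-6-(diazoacetyl)-2,3-dimethyl-2,3-dihydro-4H-pyran-4-one | [N-]=[N+]=CC(=O)C1=CC(=O)[C@H](C)[C@H](C)O1
F4 | step 17 | tert-butyl (3R)-3-[(2S,3R)-5-hydroxy-7-methoxy-2,3-dimethyl-4-oxo-3,4-dihydro-2H-chromen-6-yl]octanoate | CCCCC[C@H](CC(=O)OC(C)(C)C)c1c(O)c2c(cc1OC)O[C@@H](C)[C@@H](C)C2=O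
F5 | step 17 | tert-butyl (3R)-3-[(2S,3R)-8-bromo-5-hydroxy-7-methoxy-2,3-dimethyl-4-oxo-3,4-dihydro-2H-chromen-6-yl]octanoate | CCCCC[C@H](CC(=O)OC(C)(C)C)c1c(O)c2c(c(Br)c1OC)O[C@@H](C)[C@@H](C)C2=O
F6 | step 16 | 4-tert-butyl 1-ethyl (2R)-2-pentylbutanedioate | CCCCC[C@H](CC(=O)OC(C)(C)C)C(=O)OCC
F7 | step 16 | tert-butyl (3R)-3-({[tri(propan-2-yl)silyl]oxy}ethynyl)octanoate | CCCCC[C@H](CC(=O)OC(C)(C)C)C#CO[Si](C(C)C)(C(C)C)C(C)C
F8 | step 16 | tert-butyl (3R)-3-[(2S,3R)-5-hydroxy-2,3-dimethyl-8-(3-methylbut-2-en-1-yl)-4-oxo-7-{[tri(propan-2-yl)silyl]oxy}-3,4-dihydro-2H-chromen-6-yl]octanoate | CCCCC[C@H](CC(=O)OC(C)(C)C)c1c(O)c2c(c(CC=C(C)C)c1O[Si](C(C)C)(C(C)C)C(C)C)O[C@@H](C)[C@@H](C)C2=O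
F9 | step 16 | tert-butyl (3R)-3-[(2S,3R)-5,7-dihydroxy-2,3-dimethyl-8-(3-methylbut-2-en-1-yl)-4-oxo-3,4-dihydro-2H-chromen-6-yl]octanoate | CCCCC[C@H](CC(=O)OC(C)(C)C)c1c(O)c2c(c(CC=C(C)C)c1O)O[C@@H](C)[C@@H](C)C2=O
F10 | step 9 | 4-[(1E)-5-methylhexa-1,4-dien-1-yl]morpholine | CC(C)=CC/C=C/N1CCOCC1
F11 | step 9 | (2S,3R)-2,3-dimethyl-6-[5-methyl-2-(morpholin-4-ylmethylidene)hex-4-enoyl]-2,3-dihydro-4H-pyran-4-one | CC(C)=CCC(=CN1CCOCC1)C(=O)C2=CC(=O)[C@H](C)[C@H](C)O2
F12 | step 9 | 2-{[(2S,3R)-2,3-dimethyl-4-oxo-3,4-dihydro-2H-pyran-6-yl]carbonyl}-5-methylhex-4-enal | CC(C)=CCC(C=O)C(=O)C1=CC(=O)[C@H](C)[C@H](C)O1
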